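## The problem

Derrisdione A (15) is an achiral benzil: a 4-hydroxybenzoyl unit (ring B) is joined through a 1,2-dione to C6 of a 2,2-dimethyl-2H-chromene. Ring A is hexasubstituted; in chromene numbering C4a carries the pyran carbon C4, C5 a methoxy group, C6 the dione, C7 a free hydroxyl, C8 a prenyl group and C8a the ring oxygen O1. There is no stereocentre, so every difficulty is one of position: three phloroglucinol-type oxygens must become a methyl ether, a free chelated phenol and a pyran oxygen, and two different C5 units must go to C8 and C4a, the two ring carbons that flank the same oxygen. Direct C-prenylation of such a ring does not tell C8 from C4a (or carbon from oxygen), and a dimethylpropargyl ether on a chelated resorcinol ketone is known to favour closure onto the carbon between the two oxygens, here C8, which is the wrong one. The sensitive functions are the dione (benzilic acid rearrangement with hydroxide, attack by nucleophiles), the prenyl olefin beside the C7 hydroxyl (acid closes it to a chroman), the C3=C4 olefin and the electron-rich phenols; an oxidant such as SeO2 cannot be used once either olefin is present. The enabling feature is that C8 is ortho to the C7 oxygen, whose other ortho position C6 is blocked by the dione, while the pyran is attached through O1 at C8a and C4 at C4a. The prenyl group is therefore the retron of a 1,1-dimethylallyl ether on O7 and the pyran the retron of a 1,1-dimethylpropargyl ether on O8a (O7 and O8a denote the oxygens on C7 and C8a; O8a becomes O1).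

## Retrosynthesis

**15 to 14 (O–Si on ring B).** The ring B phenol is masked until the end, because it would otherwise compete with the chelated C7 hydroxyl in the allylation. A triisopropylsilyl ether is preferred to a tert-butyldimethylsilyl ether: once the dione is in place this ether sits para to a carbonyl, where the smaller silyl group is easily lost to base. The forward step only asks for buffered fluoride, which spares the dione and both olefins.

**14 to 10 (C8–CH2 of the prenyl group, C4a–C4 and O1–C2).** All three skeletal bonds are cut in one operation, leading back to bis-ether 10 with a 1,1-dimethylallyl group on O7 and a 1,1-dimethylpropargyl group on O8a. Against the neighbouring cuts (C-prenylation of a phloroglucinol ketone, or pyran formation before C8 is filled) this one uses the oxygens already present to deliver each carbon unit to a single ring position. Compound 10 has no pyran ring and two unsubstituted ring carbons, and both C5 units derive from simple C5 reagents. The forward reaction must move the allyl group before the propargyl group and must run in a non-acidic medium.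

**10 to 7 and 9 (O7–C of the tertiary allyl ether).** The usual route to such ethers, propargylation followed by semi-hydrogenation, cannot be used because the O8a alkyne must survive. The ether is therefore made by decarboxylative allylation of the chelated phenol 7 with the mixed carbonate 9 under zerovalent palladium catalysis. Carbonate 9 goes back to 2-methylbut-3-en-2-ol (8).

**7 to 6 (the C=O next to ring B).** The dione is traced to the deoxybenzoin 6 by benzylic oxidation. This step is placed before any olefin exists, and after the propargylation, since only in the deoxybenzoin series are the two non-chelated phenols different enough in acidity to be addressed separately.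

**6 to 5 to 3 and 4 (O–Si, then O8a–C of the propargyl ether).** In triol 3 the ring A hydroxyl para to the ketone is a vinylogous acid, the ring B hydroxyl an ordinary phenol and the ortho hydroxyl is chelated. This ladder lets the three oxygens be taken in the order propargyl (with 3-chloro-3-methylbut-1-yne, 4), silyl, allyl without auxiliary protecting groups.

**3 to 1 and 2 (aryl–C(=O) bond).** Friedel–Crafts acylation of 5-methoxyresorcinol (1) with 4-hydroxyphenylacetic acid (2) gives the whole carbon skeleton apart from the two C5 units in one step. The cuts on the other side of the ketone would need protected partners and a metal-catalysed coupling. The forward reaction has to acylate C4 of 1 (between a hydroxyl and the methoxy group) and not C2 (between the two hydroxyls).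

## Roads not taken

**Alternative 1: aryne insertion into an arylacetic acid.** The cut is made at C6–C(=O) and C7–O. Fluoride would release the C6–C7 aryne from 5-methoxy-2,2-dimethyl-8-(3-methylbut-2-enyl)-6-(trimethylsilyl)-2H-chromen-7-yl trifluoromethanesulfonate A2. The aryne would insert into the C–O bond of 2-[4-(methoxymethoxy)phenyl]acetic acid A3 to give the ortho-hydroxyaryl ketone A1.
- Merits: the C5 methoxy group should steer the carboxylate oxygen to C7 and the acyl group to C6, the ring B side chain arrives convergently, and the regiochemical question of the first acylation in the chosen route does not arise.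
- Weak points: A2 is a hexasubstituted arene that already contains the C8 prenyl group and the pyran, so the central positional problem is moved into its preparation, not solved. The aryne can undergo an ene reaction with its own prenyl side chain. A1 is a deoxybenzoin whose methylene must still be oxidised with both olefins present. The methoxymethyl group must finally be removed with acid beside an ortho-prenylphenol.
- Comparison: this road is better in convergence. The chosen plan sets against it an oxidation that precedes all olefins, a fluoride-only deprotection and far fewer steps to the key intermediate.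

**Alternative 2: aryne plus enal to build the pyran.** The cut is made at C4a–C4, C8a–O1 and O1–C2. The aryne from 3-methoxy-5-(methoxymethoxy)-6-(3-methylbut-2-enyl)-2-(trimethylsilyl)phenyl trifluoromethanesulfonate A5 would add to the carbonyl of 3-methylbut-2-enal A6. The benzoxete would open to an ortho-quinone methide and close to the chromene A4.
- Merits: three bonds and the ring in one step, with the methoxy group again directing the oxygen to C8a. A4 keeps C6–H between a methoxy and a methoxymethoxy group, an excellent site for directed metalation, so the complete dione could be introduced by acylation without any late oxidation. In this respect the road is better than the chosen one, which has to oxidise a deoxybenzoin that carries a propargyl ether.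
- Weak points: A5 must already hold the prenyl group between two oxygens, which is the same selectivity problem. Aryne–enal chromene formation needs excess aldehyde and competes with ene reaction at the prenyl group. The final acid removal of the methoxymethyl group next to the C8 prenyl group risks chroman formation.
- Comparison: the chosen plan needs no aryne precursor and places both carbon substituents through oxygens that are present from the first step.

**Alternative 3: photochemical vinylketene benzannulation.** Ring A is assembled from acyclic pieces. Irradiation of (3Z)-6-[4-(tert-butyldimethylsilyloxy)phenyl]-1-diazo-3-methoxyhex-3-en-5-yn-2-one A8 would give a vinylketene by Wolff rearrangement. Cycloaddition with triisopropyl[(5-methylhex-4-en-1-yn-1-yl)oxy]silane A9, cyclobutenone opening and six-electron electrocyclisation would give the pentasubstituted phenol A7.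
- Merits: the position of every substituent follows from the connectivity of the two partners, so no aromatic substitution selectivity is involved. This is the most rigorous regiocontrol of the four plans.
- Weak points: A8 and A9 each need several steps. A7 still lacks the pyran, which would have to be added by the propargyl ether chemistry of the chosen plan. Its diarylalkyne must be oxidised to the dione in the presence of the prenyl and chromene olefins, and the ortho-alkynylphenol can cyclise to a benzofuran.
- Comparison: the chosen plan accepts a regiochemical risk in its first step, but is much shorter and forms the dione before any olefin is present.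

Key step: step 7

Assumption: the 2-hydroxybenzils 7, 14 and 15 are written as open diones; if any exists partly as the cyclic hemiketal (2-aryl-2-hydroxybenzofuran-3-one), it is expected to react through the open phenol.

## Route

Step 1
Reactants: 1 5-methoxyresorcinol; 2 4-hydroxyphenylacetic acid
Product: 3 1-(2,4-dihydroxy-6-methoxyphenyl)-2-(4-hydroxyphenyl)ethan-1-one
Conditions: BF3·OEt2 (neat), 85 °C; aq. NaOAc work-up
Reagents that add atoms: none
Why: Friedel–Crafts acylation of a phloroglucinol monoether by an arylacetic acid in BF3·OEt2 is the standard entry to 2-hydroxydeoxybenzoins; attack at C4 of 1 (ortho to one hydroxyl, para to the other, two equivalent sites) should outweigh attack between the two hydroxyls, and the product is held as its difluoroboron chelate until the acetate work-up.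

Step 2
Reactants: 3 1-(2,4-dihydroxy-6-methoxyphenyl)-2-(4-hydroxyphenyl)ethan-1-one; 4 3-chloro-3-methylbut-1-yne
Product: 5 1-[2-hydroxy-6-methoxy-4-(2-methylbut-3-yn-2-yloxy)phenyl]-2-(4-hydroxyphenyl)ethan-1-one
Conditions: 4 (1.05 equiv), DBU (1.1 equiv), CuCl2·2H2O (0.5 mol%), MeCN, 0 °C
Reagents that add atoms: none
Why: Copper-catalysed propargylic etherification (copper acetylide/allenylidene pathway) makes tertiary aryl propargyl ethers at 0 °C; with one equivalent of DBU only the most acidic phenol, the ring A hydroxyl para to the ketone, is ionised, while the chelated ortho hydroxyl and the ring B phenol stay protonated.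

Step 3
Reactants: 5 1-[2-hydroxy-6-methoxy-4-(2-methylbut-3-yn-2-yloxy)phenyl]-2-(4-hydroxyphenyl)ethan-1-one
Product: 6 1-[2-hydroxy-6-methoxy-4-(2-methylbut-3-yn-2-yloxy)phenyl]-2-{4-[tri(propan-2-yl)silyloxy]phenyl}ethan-1-one
Conditions: TIPSCl, imidazole, DMF, 0 °C to rt
Reagents that add atoms: chlorotri(propan-2-yl)silane (TIPSCl), CC(C)[Si](Cl)(C(C)C)C(C)C
Why: Imidazole-mediated silylation of the unhindered ring B phenol; the hydroxyl hydrogen-bonded to the ketone is not silylated under these conditions, and the bulky triisopropylsilyl ether is chosen because it must later survive alkoxide, zerovalent palladium and 190 °C.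

Step 4
Reactants: 6 1-[2-hydroxy-6-methoxy-4-(2-methylbut-3-yn-2-yloxy)phenyl]-2-{4-[tri(propan-2-yl)silyloxy]phenyl}ethan-1-one
Product: 7 1-[2-hydroxy-6-methoxy-4-(2-methylbut-3-yn-2-yloxy)phenyl]-2-{4-[tri(propan-2-yl)silyloxy]phenyl}ethane-1,2-dione
Conditions: SeO2 (1.5 equiv), 1,4-dioxane/H2O (20:1), 90 °C
Reagents that add atoms: selenium dioxide, O=[Se]=O
Why: Riley oxidation of the methylene flanked by the ketone and ring B to the 1,2-dione; the propargyl ether has no propargylic C–H (its carbinol carbon is quaternary), no olefin is present yet, and 90 °C lies below the usual onset of the propargyl ether rearrangement.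

Step 5
Reactants: 8 2-methylbut-3-en-2-ol
Product: 9 tert-butyl 2-methylbut-3-en-2-yl carbonate
Conditions: n-BuLi, THF, −78 °C; Boc2O, −78 °C to rt
Reagents that add atoms: di-tert-butyl dicarbonate (Boc2O), CC(C)(C)OC(=O)OC(=O)OC(C)(C)C
Why: Acylation of the lithium tertiary alkoxide with Boc2O gives the mixed carbonate, the usual electrophile for decarboxylative allylic etherification.

Step 6
Reactants: 7 1-[2-hydroxy-6-methoxy-4-(2-methylbut-3-yn-2-yloxy)phenyl]-2-{4-[tri(propan-2-yl)silyloxy]phenyl}ethane-1,2-dione; 9 tert-butyl 2-methylbut-3-en-2-yl carbonate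
Product: 10 1-[2-methoxy-6-(2-methylbut-3-en-2-yloxy)-4-(2-methylbut-3-yn-2-yloxy)phenyl]-2-{4-[tri(propan-2-yl)silyloxy]phenyl}ethane-1,2-dione
Conditions: Pd(PPh3)4 (5 mol%), 9 (2.5 equiv), THF, 0 °C to rt
Reagents that add atoms: none
Why: Decarboxylative Tsuji–Trost O-allylation: zerovalent palladium ionises 9 to a 1,1-dimethyl-π-allyl complex and tert-butoxide, which deprotonates the chelated phenol; the phenoxide attacks the more substituted allyl terminus under kinetic control at low temperature to give the tertiary ether, and the terminal alkyne, silyl ether and dione are left alone in the absence of copper.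

Step 7
Reactants: 10 1-[2-methoxy-6-(2-methylbut-3-en-2-yloxy)-4-(2-methylbut-3-yn-2-yloxy)phenyl]-2-{4-[tri(propan-2-yl)silyloxy]phenyl}ethane-1,2-dione
Product: 14 1-[7-hydroxy-5-methoxy-2,2-dimethyl-8-(3-methylbut-2-en-1-yl)-2H-chromen-6-yl]-2-{4-[tri(propan-2-yl)silyloxy]phenyl}ethane-1,2-dione (ring B triisopropylsilyl ether of Derrisdione A), via C8-prenyl phenol propargyl ether 11 (not isolated), via ortho-allenyl phenol 12 (not isolated), via ortho-quinone methide 13 (not isolated)
Conditions: PhNEt2 (degassed, 0.05 M), Ar, 110 °C until 10 is consumed, then 190 °C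
Reagents that add atoms: none
Why: At 110 °C the O7 1,1-dimethylallyl ether undergoes an aromatic Claisen [3,3] shift through a chair transition state that joins its terminal CH2 to C8, and the dienone enolises to phenol 11, held by a hydrogen bond to the C6 carbonyl. At 190 °C the O8a 1,1-dimethylpropargyl ether shifts by [3,3] to C4a, the allenyl dienone enolises to 12, a 1,5-hydrogen shift from the new C8a hydroxyl to the central allene carbon gives ortho-quinone methide 13, and this closes the pyran. The ring is closed by a thermal oxa-6π electrocyclisation that forms O1–C2, after the propargyl shift has made C4a–C4. The closest known reactions are the thermal rearrangement of aryl 1,1-dimethylallyl ethers to ortho-prenylphenols and of aryl 1,1-dimethylpropargyl ethers to 2,2-dimethyl-2H-chromenes. No stereocentre is formed. Site selectivity comes from the substrate: C6 is blocked by the dione, so the allyl group can only be retained at C8, and once C8 is filled C4a is the only enolisable ortho position left for the propargyl unit. Order selectivity rests on the lower barrier of the strained tertiary allyl ether, hence the two temperature stages, and the basic, non-nucleophilic solvent suppresses ionisation of the tertiary ethers and acid-catalysed closure of the prenyl group onto O7.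

Step 8
Reactants: 14 1-[7-hydroxy-5-methoxy-2,2-dimethyl-8-(3-methylbut-2-en-1-yl)-2H-chromen-6-yl]-2-{4-[tri(propan-2-yl)silyloxy]phenyl}ethane-1,2-dione
Product: 15 Derrisdione A, 1-[7-hydroxy-5-methoxy-2,2-dimethyl-8-(3-methylbut-2-en-1-yl)-2H-chromen-6-yl]-2-(4-hydroxyphenyl)ethane-1,2-dione
Conditions: TBAF, AcOH (1:1), THF, 0 °C
Reagents that add atoms: none
Why: Fluoride cleavage of the aryl silyl ether, which is fast for a phenoxide para to a carbonyl; buffering with AcOH keeps the medium from inducing benzilic acid rearrangement of the dione or isomerisation of the chromene and prenyl olefins.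

## Compound list

1 | 5-methoxyresorcinol (5-methoxybenzene-1,3-diol) | COc1cc(O)cc(O)c1 | starting material
2 | 4-hydroxyphenylacetic acid | OC(=O)Cc1ccc(O)cc1 | starting material
3 | 1-(2,4-dihydroxy-6-methoxyphenyl)-2-(4-hydroxyphenyl)ethan-1-one | COc1cc(O)cc(O)c1C(=O)Cc1ccc(O)cc1 | intermediate
4 | 3-chloro-3-methylbut-1-yne | CC(C)(Cl)C#C | starting material
5 | 1-[2-hydroxy-6-methoxy-4-(2-methylbut-3-yn-2-yloxy)phenyl]-2-(4-hydroxyphenyl)ethan-1-one | COc1cc(OC(C)(C)C#C)cc(O)c1C(=O)Cc1ccc(O)cc1 | intermediate
6 | 1-[2-hydroxy-6-methoxy-4-(2-methylbut-3-yn-2-yloxy)phenyl]-2-{4-[tri(propan-2-yl)silyloxy]phenyl}ethan-1-one | COc1cc(OC(C)(C)C#C)cc(O)c1C(=O)Cc1ccc(O[Si](C(C)C)(C(C)C)C(C)C)cc1 | intermediate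
7 | 1-[2-hydroxy-6-methoxy-4-(2-methylbut-3-yn-2-yloxy)phenyl]-2-{4-[tri(propan-2-yl)silyloxy]phenyl}ethane-1,2-dione | COc1cc(OC(C)(C)C#C)cc(O)c1C(=O)C(=O)c1ccc(O[Si](C(C)C)(C(C)C)C(C)C)cc1 | intermediate
8 | 2-methylbut-3-en-2-ol | CC(C)(O)C=C | starting material
9 | tert-butyl 2-methylbut-3-en-2-yl carbonate | CC(C)(C)OC(=O)OC(C)(C)C=C | intermediate
10 | 1-[2-methoxy-6-(2-methylbut-3-en-2-yloxy)-4-(2-methylbut-3-yn-2-yloxy)phenyl]-2-{4-[tri(propan-2-yl)silyloxy]phenyl}ethane-1,2-dione | COc1cc(OC(C)(C)C#C)cc(OC(C)(C)C=C)c1C(=O)C(=O)c1ccc(O[Si](C(C)C)(C(C)C)C(C)C)cc1 | intermediate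
11 | 1-[2-hydroxy-6-methoxy-3-(3-methylbut-2-en-1-yl)-4-(2-methylbut-3-yn-2-yloxy)phenyl]-2-{4-[tri(propan-2-yl)silyloxy]phenyl}ethane-1,2-dione (C8-prenyl phenol propargyl ether) | COc1cc(OC(C)(C)C#C)c(CC=C(C)C)c(O)c1C(=O)C(=O)c1ccc(O[Si](C(C)C)(C(C)C)C(C)C)cc1 | intermediate
12 | 1-[2,4-dihydroxy-6-methoxy-5-(3-methylbuta-1,2-dien-1-yl)-3-(3-methylbut-2-en-1-yl)phenyl]-2-{4-[tri(propan-2-yl)silyloxy]phenyl}ethane-1,2-dione (ortho-allenyl phenol) | COc1c(C=C=C(C)C)c(O)c(CC=C(C)C)c(O)c1C(=O)C(=O)c1ccc(O[Si](C(C)C)(C(C)C)C(C)C)cc1 | intermediate
13 | (6Z)-3-hydroxy-5-methoxy-2-(3-methylbut-2-en-1-yl)-6-(3-methylbut-2-en-1-ylidene)-4-(oxo{4-[tri(propan-2-yl)silyloxy]phenyl}acetyl)cyclohexa-2,4-dien-1-one (ortho-quinone methide) | CC(C)=C/C=C1\C(=O)C(CC=C(C)C)=C(O)C(C(=O)C(=O)c2ccc(O[Si](C(C)C)(C(C)C)C(C)C)cc2)=C1OC | intermediate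
14 | 1-[7-hydroxy-5-methoxy-2,2-dimethyl-8-(3-methylbut-2-en-1-yl)-2H-chromen-6-yl]-2-{4-[tri(propan-2-yl)silyloxy]phenyl}ethane-1,2-dione | COc1c2c(c(CC=C(C)C)c(O)c1C(=O)C(=O)c1ccc(O[Si](C(C)C)(C(C)C)C(C)C)cc1)OC(C)(C)C=C2 | intermediate
15 | Derrisdione A, 1-[7-hydroxy-5-methoxy-2,2-dimethyl-8-(3-methylbut-2-en-1-yl)-2H-chromen-6-yl]-2-(4-hydroxyphenyl)ethane-1,2-dione (achiral) | COc1c2c(c(CC=C(C)C)c(O)c1C(=O)C(=O)c1ccc(O)cc1)OC(C)(C)C=C2 | target

## Step count and risks

Total: 8 steps. Longest linear sequence: 7 steps (steps 1, 2, 3, 4, 6, 7, 8); step 5 is a one-step side branch that supplies carbonate 9.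

**Step 7 (key step).** The most likely failure is premature rearrangement of the propargyl ether while C8 is still free, which would close the pyran onto C8. Loss of the tertiary allyl group by ionisation or elimination at high temperature, or thermal closure of the new prenyl group onto O7, are the other risks.
Fallback: it sets out from 10 and comes back at 14, and divides the cascade between two different modes of activation. Eu(fod)3 (10 mol%) in CHCl3 at 40–50 °C, chelated between the dione carbonyl and the ether oxygen, should trigger only the allyl shift, so that 11 can be isolated. The pyran is then closed at room temperature by 6-endo hydroarylation of the propargyl ether with the monovalent gold catalyst Ph3PAuNTf2 in CH2Cl2; only C4a is free for this. No compound outside the list is made (F0).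

**Step 6.** The chelated, flanked phenoxide may attack the π-allyl complex too slowly, so that the complex collapses to isoprene. The tertiary ether may also re-ionise under zerovalent palladium and drift to the linear prenyl ether.
Fallback: it sets out from 3 and comes back at 10, and builds the allyl ether by propargylation and semi-hydrogenation before the second alkyne exists.
- The ring A para hydroxyl of 3 is blocked with 4-methoxybenzyl chloride (K2CO3, acetone) to give 1-[2-hydroxy-6-methoxy-4-(4-methoxybenzyloxy)phenyl]-2-(4-hydroxyphenyl)ethan-1-one F1.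
- Silylation as in step 3 gives the ring B triisopropylsilyl ether F2, and SeO2 oxidation as in step 4 gives the benzil F3.
- The chelated hydroxyl is etherified with 4 (K2CO3, KI, CuI, acetone, 50 °C) to the 1,1-dimethylpropargyl ether F4.
- Semi-hydrogenation (H2, Pd/CaCO3 poisoned with Pb(OAc)2, quinoline) gives the 1,1-dimethylallyl ether F5.
- DDQ (CH2Cl2, pH 7 buffer) removes the 4-methoxybenzyl group to give the phenol F6, and copper-catalysed propargylation as in step 2 delivers 10.

**Step 4.** Enolisation of the hindered, chelated ketone may be slow. Longer heating then risks the onset of the propargyl ether rearrangement and partial desilylation by selenous acid.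
Fallback: it sets out from 6 and comes back at 7, and works at or below room temperature. Regitz diazo transfer (4-acetamidobenzenesulfonyl azide, DBU, MeCN) gives 2-diazo-1-[2-hydroxy-6-methoxy-4-(2-methylbut-3-yn-2-yloxy)phenyl]-2-{4-[tri(propan-2-yl)silyloxy]phenyl}ethan-1-one F7. Oxidation of the diazo carbon with dimethyldioxirane (acetone, 0 °C) gives 7.

**Step 2.** Discrimination between the ring A para hydroxyl and the ring B phenol may be incomplete, giving ring B or double etherification.
Fallback: it sets out from 3 and comes back at 6, and replaces acidity control by protecting-group control.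
- Both non-chelated phenols are silylated (TIPSCl, imidazole, DMF) to 1-{2-hydroxy-6-methoxy-4-[tri(propan-2-yl)silyloxy]phenyl}-2-{4-[tri(propan-2-yl)silyloxy]phenyl}ethan-1-one F8.
- The ring A silyl ether, activated by the para ketone, is cleaved selectively (K2CO3, MeOH, 0 °C) to 1-(2,4-dihydroxy-6-methoxyphenyl)-2-{4-[tri(propan-2-yl)silyloxy]phenyl}ethan-1-one F9.
- Propargylation of F9 with 4 (DBU, CuCl2·2H2O, MeCN, 0 °C) can now only occur at the para hydroxyl and gives 6.

**Step 1.** Acylation may take place between the two hydroxyls of 1, giving the isomeric 2,6-dihydroxy-4-methoxy ketone, which would be hard to separate.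
Fallback: it sets out from 2, uses phloroglucinol in place of 1 so that no regiochemical choice exists, and comes back at 6.
- BF3·OEt2 acylation of phloroglucinol with 2 gives 2-(4-hydroxyphenyl)-1-(2,4,6-trihydroxyphenyl)ethan-1-one F10.
- Copper-catalysed propargylation of its most acidic para hydroxyl gives 1-[2,6-dihydroxy-4-(2-methylbut-3-yn-2-yloxy)phenyl]-2-(4-hydroxyphenyl)ethan-1-one F11.
- Silylation of ring B gives 1-[2,6-dihydroxy-4-(2-methylbut-3-yn-2-yloxy)phenyl]-2-{4-[tri(propan-2-yl)silyloxy]phenyl}ethan-1-one F12.
- Monomethylation of one of the two equivalent chelated hydroxyls (Me2SO4, 1 equiv, K2CO3, acetone) gives 6.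

## Further compounds

F0 | step 7 | none | none
F1 | step 6 | 1-[2-hydroxy-6-methoxy-4-(4-methoxybenzyloxy)phenyl]-2-(4-hydroxyphenyl)ethan-1-one | COc1ccc(COc2cc(O)c(C(=O)Cc3ccc(O)cc3)c(OC)c2)cc1
F2 | step 6 | 1-[2-hydroxy-6-methoxy-4-(4-methoxybenzyloxy)phenyl]-2-{4-[tri(propan-2-yl)silyloxy]phenyl}ethan-1-one | COc1ccc(COc2cc(O)c(C(=O)Cc3ccc(O[Si](C(C)C)(C(C)C)C(C)C)cc3)c(OC)c2)cc1
F3 | step 6 | 1-[2-hydroxy-6-methoxy-4-(4-methoxybenzyloxy)phenyl]-2-{4-[tri(propan-2-yl)silyloxy]phenyl}ethane-1,2-dione | COc1ccc(COc2cc(O)c(C(=O)C(=O)c3ccc(O[Si](C(C)C)(C(C)C)C(C)C)cc3)c(OC)c2)cc1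
F4 | step 6 | 1-[2-methoxy-4-(4-methoxybenzyloxy)-6-(2-methylbut-3-yn-2-yloxy)phenyl]-2-{4-[tri(propan-2-yl)silyloxy]phenyl}ethane-1,2-dione | COc1ccc(COc2cc(OC(C)(C)C#C)c(C(=O)C(=O)c3ccc(O[Si](C(C)C)(C(C)C)C(C)C)cc3)c(OC)c2)cc1
F5 | step 6 | 1-[2-methoxy-4-(4-methoxybenzyloxy)-6-(2-methylbut-3-en-2-yloxy)phenyl]-2-{4-[tri(propan-2-yl)silyloxy]phenyl}ethane-1,2-dione | COc1ccc(COc2cc(OC(C)(C)C=C)c(C(=O)C(=O)c3ccc(O[Si](C(C)C)(C(C)C)C(C)C)cc3)c(OC)c2)cc1
F6 | step 6 | 1-[4-hydroxy-2-methoxy-6-(2-methylbut-3-en-2-yloxy)phenyl]-2-{4-[tri(propan-2-yl)silyloxy]phenyl}ethane-1,2-dione | COc1cc(O)cc(OC(C)(C)C=C)c1C(=O)C(=O)c1ccc(O[Si](C(C)C)(C(C)C)C(C)C)cc1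
F7 | step 4 | 2-diazo-1-[2-hydroxy-6-methoxy-4-(2-methylbut-3-yn-2-yloxy)phenyl]-2-{4-[tri(propan-2-yl)silyloxy]phenyl}ethan-1-one | COc1cc(OC(C)(C)C#C)cc(O)c1C(=O)C(=[N+]=[N-])c1ccc(O[Si](C(C)C)(C(C)C)C(C)C)cc1
F8 | step 2 | 1-{2-hydroxy-6-methoxy-4-[tri(propan-2-yl)silyloxy]phenyl}-2-{4-[tri(propan-2-yl)silyloxy]phenyl}ethan-1-one | COc1cc(O[Si](C(C)C)(C(C)C)C(C)C)cc(O)c1C(=O)Cc1ccc(O[Si](C(C)C)(C(C)C)C(C)C)cc1
F9 | step 2 | 1-(2,4-dihydroxy-6-methoxyphenyl)-2-{4-[tri(propan-2-yl)silyloxy]phenyl}ethan-1-one | COc1cc(O)cc(O)c1C(=O)Cc1ccc(O[Si](C(C)C)(C(C)C)C(C)C)cc1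
F10 | step 1 | 2-(4-hydroxyphenyl)-1-(2,4,6-trihydroxyphenyl)ethan-1-one | O=C(Cc1ccc(O)cc1)c1c(O)cc(O)cc1O
F11 | step 1 | 1-[2,6-dihydroxy-4-(2-methylbut-3-yn-2-yloxy)phenyl]-2-(4-hydroxyphenyl)ethan-1-one | C#CC(C)(C)Oc1cc(O)c(C(=O)Cc2ccc(O)cc2)c(O)c1
F12 | step 1 | 1-[2,6-dihydroxy-4-(2-methylbut-3-yn-2-yloxy)phenyl]-2-{4-[tri(propan-2-yl)silyloxy]phenyl}ethan-1-one | C#CC(C)(C)Oc1cc(O)c(C(=O)Cc2ccc(O[Si](C(C)C)(C(C)C)C(C)C)cc2)c(O)c1
A1 | alternative 1 | 1-[7-hydroxy-5-methoxy-2,2-dimethyl-8-(3-methylbut-2-enyl)-2H-chromen-6-yl]-2-[4-(methoxymethoxy)phenyl]ethanone | COc1c2C=CC(C)(C)Oc2c(CC=C(C)C)c(O)c1C(=O)Cc1ccc(OCOC)cc1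
A2 | alternative 1 | 5-methoxy-2,2-dimethyl-8-(3-methylbut-2-enyl)-6-(trimethylsilyl)-2H-chromen-7-yl trifluoromethanesulfonate | COc1c2C=CC(C)(C)Oc2c(CC=C(C)C)c(OS(=O)(=O)C(F)(F)F)c1[Si](C)(C)C
A3 | alternative 1 | 2-[4-(methoxymethoxy)phenyl]acetic acid | COCOc1ccc(CC(=O)O)cc1
A4 | alternative 2 | 5-methoxy-7-(methoxymethoxy)-2,2-dimethyl-8-(3-methylbut-2-enyl)-2H-chromene | COc1cc(OCOC)c(CC=C(C)C)c2OC(C)(C)C=Cc12
A5 | alternative 2 | 3-methoxy-5-(methoxymethoxy)-6-(3-methylbut-2-enyl)-2-(trimethylsilyl)phenyl trifluoromethanesulfonate | COc1cc(OCOC)c(CC=C(C)C)c(OS(=O)(=O)C(F)(F)F)c1[Si](C)(C)C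
A6 | alternative 2 | 3-methylbut-2-enal | CC(C)=CC=O
A7 | alternative 3 | 2-{[4-(tert-butyldimethylsilyloxy)phenyl]ethynyl}-3-methoxy-6-(3-methylbut-2-enyl)-5-(triisopropylsilyloxy)phenol | COc1cc(O[Si](C(C)C)(C(C)C)C(C)C)c(CC=C(C)C)c(O)c1C#Cc1ccc(O[Si](C)(C)C(C)(C)C)cc1
A8 | alternative 3 | (3Z)-6-[4-(tert-butyldimethylsilyloxy)phenyl]-1-diazo-3-methoxyhex-3-en-5-yn-2-one | [N-]=[N+]=CC(=O)/C(OC)=C/C#Cc1ccc(O[Si](C)(C)C(C)(C)C)cc1
A9 | alternative 3 | triisopropyl[(5-methylhex-4-en-1-yn-1-yl)oxy]silane | CC(C)=CCC#CO[Si](C(C)C)(C(C)C)C(C)C
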